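**The question.** One question stands, put to each flask in turn: how much complex with one exchanged it holds at 2.0 min.

| flask | starting complex | incoming ligand | remark | time |
|---|---|---|---|---|
| south-west | 2.0 × 10⁻⁴ M | 0.71 equiv | run made earlier |  |
| east | 2.0 × 10⁻⁴ M | 3.4 equiv | run made earlier |  |
| blue | 2.0 × 10⁻⁴ M | 0.500 equiv |  | 2.0 min |
| violet | 2.0 × 10⁻⁴ M | 1.00 equiv |  | 2.0 min |
| ochre | 2.0 × 10⁻⁴ M | 2.50 equiv |  | 2.0 min |

| run | time / s | complex with one exchanged / % | complex with two exchanged / % | starting complex / % |
|---|---|---|---|---|
| south-west | 15.0 | 15 | 8 | 56 |
| south-west | 30.0 | 26 | 10 | 50 |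
| south-west | 50.0 | 30 | 10 | 45 |
| south-west | 60.0 | 32 | 7 | 39 |
| east | 10.0 | 28 | 32 | 31 |
| east | 12.0 | 31 | 33 | 26 |
| east | 25.0 | 43 | 37 | 18 |
| east | 60.0 | 46 | 38 | 10 |

(scatter of a reading: 2 percentage points)

- how much complex with one exchanged is there at the end, in percent of the starting complex charged: for each flask in turn (blue, violet, ochre)



**Fast rung.** Material leaves the read complexes early: at 15.0 s the south-west readings sum to 79.0% of the charge.

**Middle rung.** Integrating a first-order fall from the charge to the first reading gives the starting complex a half-life of 5.92 s in the east run and 17.9 s in the south-west run, slower at the smaller ligand charge.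

**Slow rung.** Between 25.0 s and 60.0 s the east run's complex with one exchanged moves 3 percentage points, against a scatter of 2 points. The asked time is 6.70 south-west half-lives, longer than that rung, so the new flasks are reckoned near their plateau.

**Carried ratio.** Divide the square of complex with one exchanged by the product of starting complex and complex with two exchanged. If each step swaps one ligand, free ligand cancels from this quotient. The last readings give 5.57 in the east run and 3.75 in the south-west run. Their mean, 4.66, is the exchange ratio, that quotient at the plateau, a comproportionation constant.

**Ceiling.** With this ratio held fixed, the share of complex with one exchanged among the read complexes peaks where starting complex and complex with two exchanged are equal, at 51.9%. This reckoning puts ochre just under that ceiling, violet under ochre, and blue under violet, since blue is charged below the south-west run.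

**Forecast.** The forecast, for an exchange that has “almost levelled off”, gives 32%, 45% and 49%.

**Result.** The flasks hold 30.1%, 42.5% and 48.2%, with ochre below the ceiling.

    starting complex + incoming ligand ⇌ leaving ligand + complex with one exchanged (K = 2.40, k = 210 M⁻¹ s⁻¹)
    complex with one exchanged + incoming ligand ⇌ leaving ligand + complex with two exchanged (K = 0.490, k = 579 M⁻¹ s⁻¹)
    starting complex ⇌ dormant form (K = 0.373, k = 1.48 s⁻¹)

**Ratio applied.** Ochre carries 15.6% starting complex and 30.5% complex with two exchanged, and the exchange ratio turns these into 47.0% of complex with one exchanged. Blue carries 47.7% and 4.33% at 2.00 min, from which the same ratio gives 31.0%, and at that time blue holds 30.1% of complex with one exchanged.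

All runs stem from a simulated flask with made-up constants, noise included.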